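**Retrosynthetic overview**
1. The (3S)-isoflavan comes from the (6aS,11aS)-pterocarpan by hydrogenolysis of its benzylic C11a–O bond. The dihydrofuran ring is made only to be reopened.
2. The pterocarpan comes from the cis-(3S,4S)-2'-hydroxyisoflavan-4-ol by SN1 closure. That alcohol comes from the achiral isoflavone by a Ru transfer-hydrogenation cascade with DKR, which sets C3 and C4 together.
3. The isoflavone comes from a flavanone. The aryl group is first placed on C2, then moved to C3 by an I(III)-induced 1,2-aryl shift.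
4. The flavanone comes from a 2'-hydroxychalcone by oxa-Michael closure. The chalcone comes from an acetophenone and a benzaldehyde (Claisen–Schmidt), and the extra A-ring oxygen comes from an Elbs oxidation.
5. Ring order: pyranone (as flavanone), aryl shift inside it, transient dihydrofuran, reopening. This is the order of chalcone isomerase, isoflavone synthase, isoflavone/vestitone reductase, pterocarpan synthase and pterocarpan reductase.

Assumption: the given SMILES is the (3S)-isoflavan (same spatial arrangement as (S)-equol), and compounds 1 and 5 are bought as catalogue chemicals.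

**Step 1**
Reactants: 1 2'-hydroxy-3',4'-dimethoxyacetophenone
Product: 3 2',5'-dihydroxy-3',4'-dimethoxyacetophenone, via potassium aryl sulfate 2 (not isolated)
Conditions: K2S2O8 (1.1 equiv), 10% aq NaOH, 10–20 °C, 24 h; extract unreacted 1 at pH 5; then conc. HCl, 90 °C, 1 h
Reagents that add atoms: potassium persulfate, [K+].[K+].[O-]S(=O)(=O)OOS(=O)(=O)[O-]
Why: Elbs persulfate oxidation, in which the phenoxide attacks the peroxide oxygen through its only free para carbon (C5') to give aryl sulfate 2, and acid then cleaves the S–O bond to give the hydroquinone.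

**Step 2**
Reactants: 3 2',5'-dihydroxy-3',4'-dimethoxyacetophenone
Product: 4 5'-(benzyloxy)-2'-hydroxy-3',4'-dimethoxyacetophenone
Conditions: BnBr (1.05 equiv), K2CO3 (1.2 equiv), acetone, reflux, N2
Reagents that add atoms: benzyl bromide, BrCc1ccccc1
Why: Williamson etherification, selective because the 2'-OH is hydrogen-bonded to the ketone and flanked by OMe, so only the 5'-OH is alkylated with one equivalent of halide.

**Step 3**
Reactants: 5 2-hydroxy-3,4-dimethoxybenzaldehyde
Product: 6 2-(benzyloxy)-3,4-dimethoxybenzaldehyde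
Conditions: BnBr (1.2 equiv), K2CO3 (1.5 equiv), DMF, 60 °C
Reagents that add atoms: benzyl bromide, BrCc1ccccc1
Why: Williamson etherification of the single phenol, which must be masked before any I(III) oxidant is used.

**Step 4**
Reactants: 4 5'-(benzyloxy)-2'-hydroxy-3',4'-dimethoxyacetophenone; 6 2-(benzyloxy)-3,4-dimethoxybenzaldehyde
Product: 8 rac-6-(benzyloxy)-2-[2-(benzyloxy)-3,4-dimethoxyphenyl]-7,8-dimethoxychroman-4-one (flavanone), via (E)-2'-hydroxychalcone 7 (not isolated)
Conditions: 50% aq KOH (6 equiv), EtOH, rt, 36 h; then AcOH to pH 6, reflux, 24 h (one pot; residual 7 recycled)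
Reagents that add atoms: none
Why: Claisen–Schmidt condensation followed by 6-endo oxa-Michael closure in the KOAc/AcOH buffer made on neutralisation (the chalcone isomerase step); the new C2 centre is racemic, which does not matter because step 5 erases it.

**Step 5 (key step)**
Reactants: 8 rac-flavanone
Product: 10 6-(benzyloxy)-3-[2-(benzyloxy)-3,4-dimethoxyphenyl]-7,8-dimethoxy-4H-chromen-4-one (isoflavone), via trans-3-iodanylflavanone 9 (not isolated)
Conditions: PhI(OH)OTs (1.2 equiv), MeCN, reflux, 6 h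
Reagents that add atoms: none
Why: Hypervalent-iodine oxidative 2→3 aryl migration of a flavanone (the isoflavone synthase step), in which the enol is iodinated at C3 anti to the 2-aryl group, the para-methoxy-activated aryl ring bridges as a phenonium ion while PhI leaves, and the O1-stabilised C2 oxocarbenium ion loses H3; O1 is already a ring ether and both phenols are benzylated, so no free phenol meets I(III).

**Step 6**
Reactants: 10 isoflavone
Product: 12 (3S,4S)-6-(benzyloxy)-3-[2-(benzyloxy)-3,4-dimethoxyphenyl]-7,8-dimethoxychroman-4-ol (cis-isoflavan-4-ol), via racemising isoflavanone 11 (not isolated)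
Conditions: RuCl[(S,S)-TsDPEN](p-cymene) (2 mol %), HCO2H/Et3N 5:2, EtOAc, 40 °C, 48 h; recrystallise
Reagents that add atoms: none
Why: Noyori asymmetric transfer-hydrogenation cascade with dynamic kinetic resolution (the isoflavone reductase and vestitone reductase steps), in which Ru–H adds 1,4 to the chromone, isoflavanone 11 racemises fast at its acidic C3–H, and the (S,S)-catalyst reduces only the (3S)-ketone to the (4S)-carbinol with the same facial sense as 4-chromanone, so C3 and C4 are set together as the cis pair.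

**Step 7**
Reactants: 12 cis-(3S,4S)-isoflavan-4-ol
Product: 15 (3S)-3-(2-hydroxy-3,4-dimethoxyphenyl)-7,8-dimethoxychroman-6-ol (target), via debenzylated isoflavan-4-ol 13 (not isolated), via pterocarpan 14 (not isolated)
Conditions: H2 (1 atm), 10% Pd/C, EtOH, rt, 3 h; then conc. HCl (0.2 equiv), rt, 1 h; then H2 (5 bar), 40 °C, 16 h (one pot)
Reagents that add atoms: none
Why: Hydrogenolysis, SN1 ring closure and hydrogenolysis in one flask (the pterocarpan synthase and pterocarpan reductase steps), in which neutral Pd/C–H2 removes both benzyl ethers, a trace of HCl ionises C4–OH (cation stabilised by O1 and the para 7-OMe), the neighbouring 2'-OH traps it as the only possible cis-fused dihydrofuran 14, and its benzylic C11a–O bond is then cleaved; no bond to C3 is ever broken, so the (3S) centre is kept while C4 becomes CH2.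

**Compound list**
1 | 2'-hydroxy-3',4'-dimethoxyacetophenone | CC(=O)c1ccc(OC)c(OC)c1O | starting material
2 | potassium 5-acetyl-4-hydroxy-2,3-dimethoxyphenyl sulfate | CC(=O)c1cc(OS(=O)(=O)[O-])c(OC)c(OC)c1O.[K+] | intermediate
3 | 2',5'-dihydroxy-3',4'-dimethoxyacetophenone | CC(=O)c1cc(O)c(OC)c(OC)c1O | intermediate
4 | 5'-(benzyloxy)-2'-hydroxy-3',4'-dimethoxyacetophenone | CC(=O)c1cc(OCc2ccccc2)c(OC)c(OC)c1O | intermediate
5 | 2-hydroxy-3,4-dimethoxybenzaldehyde | O=Cc1ccc(OC)c(OC)c1O | starting material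
6 | 2-(benzyloxy)-3,4-dimethoxybenzaldehyde | O=Cc1ccc(OC)c(OC)c1OCc1ccccc1 | intermediate
7 | (E)-1-[5-(benzyloxy)-2-hydroxy-3,4-dimethoxyphenyl]-3-[2-(benzyloxy)-3,4-dimethoxyphenyl]prop-2-en-1-one | O=C(/C=C/c1ccc(OC)c(OC)c1OCc1ccccc1)c1cc(OCc2ccccc2)c(OC)c(OC)c1O | intermediate
8 | rac-6-(benzyloxy)-2-[2-(benzyloxy)-3,4-dimethoxyphenyl]-7,8-dimethoxychroman-4-one | O=C1CC(c2ccc(OC)c(OC)c2OCc2ccccc2)Oc2c1cc(OCc1ccccc1)c(OC)c2OC | intermediate
9 | rac-trans-3-[phenyl(tosyloxy)-λ3-iodanyl] derivative of flavanone 8 | O=C1C(I(c2ccccc2)OS(=O)(=O)c2ccc(C)cc2)C(c2ccc(OC)c(OC)c2OCc2ccccc2)Oc2c1cc(OCc1ccccc1)c(OC)c2OC | intermediate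
10 | 6-(benzyloxy)-3-[2-(benzyloxy)-3,4-dimethoxyphenyl]-7,8-dimethoxy-4H-chromen-4-one | O=c1c(-c2ccc(OC)c(OC)c2OCc2ccccc2)coc2c1cc(OCc1ccccc1)c(OC)c2OC | intermediate
11 | rac-6-(benzyloxy)-3-[2-(benzyloxy)-3,4-dimethoxyphenyl]-7,8-dimethoxychroman-4-one (enantiomers interconvert) | COc1ccc(C2COc3c(cc(OCc4ccccc4)c(OC)c3OC)C2=O)c(OCc2ccccc2)c1OC | intermediate
12 | (3S,4S)-6-(benzyloxy)-3-[2-(benzyloxy)-3,4-dimethoxyphenyl]-7,8-dimethoxychroman-4-ol (aryl and OH cis) | COc1ccc([C@H]2COc3c(cc(OCc4ccccc4)c(OC)c3OC)[C@H]2O)c(OCc2ccccc2)c1OC | intermediate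
13 | (3S,4S)-3-(2-hydroxy-3,4-dimethoxyphenyl)-7,8-dimethoxychroman-4,6-diol | COc1ccc([C@H]2COc3c(cc(O)c(OC)c3OC)[C@H]2O)c(O)c1OC | intermediate
14 | (6aS,11aS)-2-hydroxy-3,4,9,10-tetramethoxypterocarpan (cis-fused) | COc1ccc2[C@H]3COc4c(cc(O)c(OC)c4OC)[C@H]3Oc2c1OC | intermediate
15 | (3S)-6,2'-dihydroxy-7,8,3',4'-tetramethoxyisoflavan | COc1ccc([C@H]2COc3c(cc(O)c(OC)c3OC)C2)c(O)c1OC | target

**Totals**
Total steps: 7. Longest linear sequence: 6 (1 → 3 → 4 → 8 → 10 → 12 → 15).

**Three steps most likely to fail**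

Step 5 (aryl shift on the flavanone). The risks are dehydrogenation to the flavone, ring contraction, and attack of I(III) on the very electron-rich B ring. The fallback moves the aryl shift to the open-chain stage and closes the ring afterwards.
- It sets out from chalcone 7, isolated by acidifying after the KOH stage of step 4.
- Ac2O/pyridine gives the 2'-acetoxychalcone F1.
- Tl(NO3)3·3H2O in MeOH/HC(OMe)3 at rt gives the rac-α-aryl-β,β-dimethoxypropiophenone F2.
- HCl in MeOH at reflux removes the acetate and closes the pyranone, which returns to the route at isoflavone 10.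
- This path also covers a poor chalcone/flavanone equilibrium in step 4.

Step 1 (Elbs oxidation). The risks are low conversion and tar formation. The fallback brings in the oxygen through a carbon substituent.
- It sets out from 1.
- Duff formylation (hexamethylenetetramine, TFA, 80 °C) goes para to the phenol and gives 5-acetyl-4-hydroxy-2,3-dimethoxybenzaldehyde F3.
- Dakin oxidation (H2O2, aq NaOH, 0 °C) takes the aldehyde, which reacts much faster than the chelated ketone, through 5-acetyl-4-hydroxy-2,3-dimethoxyphenyl formate F4.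
- F4 is hydrolysed in the same flask, which returns to the route at 3.

Step 7 (acid/Pd cascade). The risks are E1 loss of H3 from the C4 cation, giving an isoflav-3-ene and loss of ee, and sluggish C–O hydrogenolysis. The fallback removes the C4 oxygen by a radical path that involves no cation.
- It sets out from 12.
- 1,1'-Thiocarbonyldiimidazole with DMAP in 1,2-dichloroethane at reflux gives the (3S,4S)-4-O-(imidazol-1-ylthiocarbonyl) derivative F5.
- Barton–McCombie reduction (Bu3SnH, AIBN, toluene, 90 °C) gives (3S)-6-(benzyloxy)-3-[2-(benzyloxy)-3,4-dimethoxyphenyl]-7,8-dimethoxychromane F6.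
- Neutral H2, Pd/C in EtOAc/EtOH returns to the route at 15.

**Further compounds**
F1 | step 5 | (E)-4-(benzyloxy)-2-{3-[2-(benzyloxy)-3,4-dimethoxyphenyl]acryloyl}-5,6-dimethoxyphenyl acetate | CC(=O)Oc1c(C(=O)/C=C/c2ccc(OC)c(OC)c2OCc2ccccc2)cc(OCc2ccccc2)c(OC)c1OC
F2 | step 5 | rac-4-(benzyloxy)-2-{2-[2-(benzyloxy)-3,4-dimethoxyphenyl]-3,3-dimethoxypropanoyl}-5,6-dimethoxyphenyl acetate | CC(=O)Oc1c(C(=O)C(C(OC)OC)c2ccc(OC)c(OC)c2OCc2ccccc2)cc(OCc2ccccc2)c(OC)c1OC
F3 | step 1 | 5-acetyl-4-hydroxy-2,3-dimethoxybenzaldehyde | CC(=O)c1cc(C=O)c(OC)c(OC)c1O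
F4 | step 1 | 5-acetyl-4-hydroxy-2,3-dimethoxyphenyl formate | CC(=O)c1cc(OC=O)c(OC)c(OC)c1O
F5 | step 7 | O-{(3S,4S)-6-(benzyloxy)-3-[2-(benzyloxy)-3,4-dimethoxyphenyl]-7,8-dimethoxychroman-4-yl} 1H-imidazole-1-carbothioate | COc1ccc([C@H]2COc3c(cc(OCc4ccccc4)c(OC)c3OC)[C@H]2OC(=S)n2ccnc2)c(OCc2ccccc2)c1OC
F6 | step 7 | (3S)-6-(benzyloxy)-3-[2-(benzyloxy)-3,4-dimethoxyphenyl]-7,8-dimethoxychromane | COc1ccc([C@H]2COc3c(cc(OCc4ccccc4)c(OC)c3OC)C2)c(OCc2ccccc2)c1OC
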